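Begin with how slow zeta has become: from 30.0 min to 40.0 min the substrate reading drops by only 4.1 percentage points, so extrapolating along the clock is weak footing, and you should reckon against [substrate] instead.

the same everywhere: substrate 0.50 M

| flask | reagent | remark | time |
|---|---|---|---|
| zeta | 0.55 M | the very flask that is asked about, followed so far |  |
| eta | 0.28 M | run made earlier |  |
| flask | 0.550 M |  | 3.0 h |

| run | time / min | substrate / % | mono adduct / % |
|---|---|---|---|
| zeta | 2.00 | 87.4 | 13.1 |
| zeta | 6.00 | 67.5 | 28.8 |
| zeta | 10.0 | 56.4 | 38.0 |
| zeta | 15.0 | 47.8 | 45.7 |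
| zeta | 20.0 | 42.4 | 50.5 |
| zeta | 30.0 | 33.9 | 57.7 |
| zeta | 40.0 | 29.8 | 60.8 |
| eta | 10.0 | 75.8 | 22.6 |
| eta | 15.0 | 69.3 | 28.7 |
| eta | 25.0 | 63.0 | 33.9 |
| eta | 40.0 | 58.5 | 37.8 |
| eta | 50.0 | 57.0 | 38.5 |
| eta | 80.0 | 54.0 | 39.6 |
| eta | 120 | 52.3 | 41.1 |

(readings scatter by 0.5 percentage points)

* how much substrate there is at 3.0 h, in percent of the substrate charged
* how much mono adduct there is at 3.0 h, in percent of the substrate charged
* how much bis adduct there is at 3.0 h, in percent of the substrate charged

- a reading or a percentage of mono adduct counts all its forms, free or not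

Call the gap what remains of the charge after the substrate and mono adduct readings. Suppose it grows by a step that takes reagent from a partner held at a steady dissolved level. Then in the selectivity factor, the gap's rate over the substrate's, reagent cancels, leaving a constant over [substrate], and integrating makes the gap linear in ln[substrate].

Test this on zeta. The gap is 5.60% at 10.0 min and 9.40% at 40.0 min, so the gap gained per factor e of falling [substrate] is 6 points. At 20.0 min this line gives 7.30% against a reading of 7.10%. The mono adduct reading climbs meanwhile from 38.0% to 60.8%, so take the steady partner to be some part of that reading, which counts all forms.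

Commit to this: one further factor of 2 in [substrate] puts the gap of the asked flask near 13.6%.

The forecast, whose bis adduct stands higher, gives 16% substrate, 66% mono adduct and 18% bis adduct, noting: “Bis adduct keeps forming at about 0.1%/min in zeta”. The flask gives 16.8% substrate, 70.3% mono adduct and 9.29% bis adduct.

    substrate + reagent → mono adduct (k = 0.00240 M⁻¹ s⁻¹)
    reagent + mono adduct → bis adduct (k = 0.00120 M⁻¹ s⁻¹)
    crystals ⇌ mono adduct, rate k3*(cs3 - [mono adduct]) while solid is left; crystals form when [mono adduct] > cs3 (solubility = 33.0 mM, k = 0.00450 s⁻¹)
    substrate + mono adduct → side product (k = 1.40 × 10⁻⁴ M⁻¹ s⁻¹)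
    reagent ⇌ dormant form (K = 3.00, k = 2.00 × 10⁻⁴ s⁻¹)

At that substrate the line gives a gap of 12.8%, and the flask's gap is 12.9%, made of 9.29% bis adduct and 3.64% side product. At 3.00 h the half-life of dissolved mono adduct by its reaction with reagent, 12 h, is longer than the time 3.0 h, while crystals stand at 63.6% of the substrate charged, counted within the 70.3% mono adduct.

Now take the neighbour flask charged with 0.85 M substrate. The same constant in molar terms, counted from the start down to 40.7% substrate, gives a gap of 3.15%. The computed gap is 9.96%, with 3.85% bis adduct and 6.11% side product.

(The numbers in the tables are calculated with made-up constants; scatter was added.)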